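**Retrosynthetic overview**
1. Feature: in the 3(2H)-furanone ring (O–C3=C2–C1(=O)–C10, germacrane numbering) the ring oxygen joins C3 to the quaternary C10 that sits next to the C1 carbonyl. This is the pattern left when a C3 ketone oxygen opens a 1,10-epoxide of the ten-membered carbocycle at its tertiary carbon.
2. Endgame: target ⇐ C1 oxidation and C15 desilylation ⇐ BF3-induced epoxy-ketone cyclisation (O–C10 bond) ⇐ peracid epoxidation of the E C1=C10 alkene of a 3-oxogermacra-1(10),4-dienolide.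
3. Carbocycle: C3–C4 by intramolecular Nozaki–Hiyama–Kishi coupling of a Z vinyl iodide with an aldehyde; C7–C8 by zinc Barbier allylation of a 3-(bromomethyl)butenolide (C4–C7, C11–C13, C15) with a C8 aldehyde (C8–C10, C1–C3, C14), so that C7 is the nucleophilic carbon.
4. Ring order: γ-lactone (as butenolide, by ring-closing metathesis) → ten-membered carbocycle → oxirane → oxygen-bridged dihydrofuran → furanone. C6 comes from a lipase resolution, C7 and C8 from C6 in the Barbier step, C10 from the epoxide by inversion.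

Key step: step 20

Remark: germacrane numbering is used throughout (C1–C10 ring, C11–C13 lactone, C14 methyl on C10, C15 on C4); the target is (6S,7S,8R,10R), with the C8 oxygen trans to the C7–C11 bond on the ten-membered ring.

**Route**

Step 1
Reactants: 1 2-butyne-1,4-diol
Product: 2 4-(tert-butyldimethylsilyloxy)but-2-yn-1-ol
Conditions: TBSCl (1 equiv), imidazole, 1 (3 equiv), DMF, 0 °C to rt
Reagents that add atoms: tert-butyldimethylsilyl chloride, C[Si](C)(Cl)C(C)(C)C
Why: Silyl ether formation; the symmetric diol in excess should make the mono-ether the main product, and no stereocentre is involved.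

Step 2
Reactants: 2 4-(tert-butyldimethylsilyloxy)but-2-yn-1-ol
Product: 4 (Z)-4-(tert-butyldimethylsilyloxy)-3-iodobut-2-en-1-ol, via cyclic alkenylaluminate 3 (not isolated)
Conditions: NaAlH2(OCH2CH2OCH3)2 (Red-Al), THF, 0 °C to rt; then I2, THF, −78 °C
Reagents that add atoms: iodine, II
Why: Hydroxyl-directed trans-hydroalumination places aluminium on the distal alkyne carbon in a five-membered aluminate, and iodinolysis with retention should give the Z vinyl iodide with iodine cis to the carbinol carbon (later C6), the geometry needed for C4=C5.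

Step 3
Reactants: 4 (Z)-4-(tert-butyldimethylsilyloxy)-3-iodobut-2-en-1-ol
Product: 5 (Z)-4-(tert-butyldimethylsilyloxy)-3-iodobut-2-enal
Conditions: MnO2, CH2Cl2, rt
Reagents that add atoms: none
Why: Allylic oxidation with MnO2 is neutral and should leave the Z iodoalkene and the silyl ether untouched.

Step 4
Reactants: 5 (Z)-4-(tert-butyldimethylsilyloxy)-3-iodobut-2-enal; 6 vinylmagnesium bromide (CH2=CHMgBr)
Product: 7 racemic (Z)-6-(tert-butyldimethylsilyloxy)-5-iodohexa-1,4-dien-3-ol
Conditions: THF, −78 °C; aq NH4Cl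
Reagents that add atoms: none
Why: Grignard 1,2-addition to the enal at low temperature; the C6 carbinol forms as a racemate that is resolved in step 5.

Step 5
Reactants: 7 racemic (Z)-6-(tert-butyldimethylsilyloxy)-5-iodohexa-1,4-dien-3-ol
Product: 8 (3R,4Z)-6-(tert-butyldimethylsilyloxy)-5-iodohexa-1,4-dien-3-yl acetate
Conditions: Novozym 435 (immobilised Candida antarctica lipase B), vinyl acetate, hexane, 30 °C, stopped near half conversion
Reagents that add atoms: vinyl acetate, C=COC(C)=O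
Why: Lipase-catalysed kinetic resolution by transesterification; by the Kazlauskas rule the enantiomer with the small vinyl and the large iodoalkenyl group arranged as in the R alcohol should be acylated, which fixes C6, while the S alcohol stays behind and is separated.

Step 6
Reactants: 8 (3R,4Z)-6-(tert-butyldimethylsilyloxy)-5-iodohexa-1,4-dien-3-yl acetate
Product: 9 (3R,4Z)-6-(tert-butyldimethylsilyloxy)-5-iodohexa-1,4-dien-3-ol
Conditions: K2CO3 (cat.), MeOH, 0 °C
Reagents that add atoms: none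
Why: Base-catalysed methanolysis of the acetate frees the R alcohol without touching C6, the silyl ether or the vinyl iodide.

Step 7
Reactants: 9 (3R,4Z)-6-(tert-butyldimethylsilyloxy)-5-iodohexa-1,4-dien-3-ol; 10 2-(bromomethyl)acrylic acid
Product: 11 (3R,4Z)-6-(tert-butyldimethylsilyloxy)-5-iodohexa-1,4-dien-3-yl 2-(bromomethyl)acrylate
Conditions: DCC, DMAP (5 mol %), CH2Cl2, −20 to 0 °C
Reagents that add atoms: none
Why: Steglich esterification; low temperature and catalytic DMAP should spare the allylic bromide, and C6 is retained because its C–O bond is not broken.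

Step 8
Reactants: 11 (3R,4Z)-6-(tert-butyldimethylsilyloxy)-5-iodohexa-1,4-dien-3-yl 2-(bromomethyl)acrylate
Product: 12 (R)-3-(bromomethyl)-5-[(Z)-3-(tert-butyldimethylsilyloxy)-2-iodoprop-1-enyl]furan-2(5H)-one
Conditions: second-generation Grubbs catalyst RuCl2(=CHPh)(PCy3)(H2IMes) (5 mol %), CH2Cl2, 40 °C
Reagents that add atoms: none
Why: Ring-closing metathesis of an acrylate ester of an allylic alcohol: the carbene loads on the terminal vinyl group and closes onto the 1,1-disubstituted acrylate to give the butenolide, while the trisubstituted iodoalkene stays out and C6 is unchanged.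

Step 9
Reactants: 13 4-(tert-butyldimethylsilyloxy)but-1-yne; 14 ethylene oxide
Product: 17 (E)-6-(tert-butyldimethylsilyloxy)-4-methylhex-3-en-1-ol, via alkenyldimethylalane 15 (not isolated), via lithium alkenylalanate 16 (not isolated)
Conditions: AlMe3, Cp2ZrCl2 (20 mol %), CH2Cl2, 0 °C to rt; then n-BuLi, THF, −78 °C; then 14, −78 to 0 °C
Reagents that add atoms: trimethylaluminium, C[Al](C)C
Why: Negishi zirconium-catalysed carboalumination adds methyl and aluminium syn across the alkyne, which fixes the E geometry of the later C1=C10 bond, and the alanate made with n-BuLi opens ethylene oxide by alkenyl transfer with retention.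

Step 10
Reactants: 17 (E)-6-(tert-butyldimethylsilyloxy)-4-methylhex-3-en-1-ol
Product: 18 tert-butyl{[(E)-6-(4-methoxybenzyloxy)-3-methylhex-3-enyl]oxy}dimethylsilane
Conditions: NaH, 4-methoxybenzyl chloride, Bu4NI (cat.), THF/DMF, 0 °C to rt
Reagents that add atoms: 4-methoxybenzyl chloride, COc1ccc(CCl)cc1
Why: Williamson ether synthesis on the primary alkoxide; the silyl ether and the alkene are inert to NaH.

Step 11
Reactants: 18 tert-butyl{[(E)-6-(4-methoxybenzyloxy)-3-methylhex-3-enyl]oxy}dimethylsilane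
Product: 19 (E)-6-(4-methoxybenzyloxy)-3-methylhex-3-en-1-ol
Conditions: Bu4NF, THF, 0 °C to rt
Reagents that add atoms: none
Why: Fluoride-mediated desilylation frees the primary alcohol that becomes C8 and leaves the PMB ether.

Step 12
Reactants: 19 (E)-6-(4-methoxybenzyloxy)-3-methylhex-3-en-1-ol
Product: 20 (E)-6-(4-methoxybenzyloxy)-3-methylhex-3-enal
Conditions: Dess–Martin periodinane, NaHCO3, CH2Cl2, 0 °C; used at once
Reagents that add atoms: none
Why: Dess–Martin oxidation under bicarbonate buffering should give the β,γ-unsaturated aldehyde without moving the alkene into conjugation.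

Step 13
Reactants: 12 (R)-3-(bromomethyl)-5-[(Z)-3-(tert-butyldimethylsilyloxy)-2-iodoprop-1-enyl]furan-2(5H)-one; 20 (E)-6-(4-methoxybenzyloxy)-3-methylhex-3-enal
Product: 22 (4S,5R)-5-[(Z)-3-(tert-butyldimethylsilyloxy)-2-iodoprop-1-enyl]-4-[(1R,3E)-1-hydroxy-6-(4-methoxybenzyloxy)-3-methylhex-3-enyl]-3-methylenedihydrofuran-2(3H)-one, via allylzinc bromide 21 (not isolated)
Conditions: Zn dust, THF/sat. aq NH4Cl, 0 °C to rt
Reagents that add atoms: none
Why: Zinc Barbier allylation of a 3-(bromomethyl)butenolide: the allylzinc reacts through C7 (SE2') in a chair-like six-membered transition state with the aldehyde chain equatorial and the new bond anti to the C6 substituent, which should set C7 trans to C6 on the lactone and C8 with its oxygen syn to C11 along the C6–C9 chain, as in the target.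

Step 14
Reactants: 22 the Barbier alcohol; 23 crotonic anhydride
Product: 24 (1R,3E)-1-[(2R,3S)-2-[(Z)-3-(tert-butyldimethylsilyloxy)-2-iodoprop-1-enyl]-4-methylene-5-oxotetrahydrofuran-3-yl]-6-(4-methoxybenzyloxy)-3-methylhex-3-enyl (E)-but-2-enoate
Conditions: pyridine, DMAP (cat.), CH2Cl2, 0 °C
Reagents that add atoms: none
Why: DMAP-catalysed acylation of the secondary alcohol by the anhydride installs the crotonate with retention at C8.

Step 15
Reactants: 24 the C8 crotonate
Product: 25 (1R,3E)-1-[(2R,3S)-2-[(Z)-3-(tert-butyldimethylsilyloxy)-2-iodoprop-1-enyl]-4-methylene-5-oxotetrahydrofuran-3-yl]-6-hydroxy-3-methylhex-3-enyl (E)-but-2-enoate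
Conditions: DDQ, CH2Cl2/pH 7 buffer, 0 °C
Reagents that add atoms: none
Why: Oxidative cleavage of the PMB ether by DDQ should leave the silyl ether, the vinyl iodide and the Michael acceptors alone.

Step 16
Reactants: 25 the C3 primary alcohol
Product: 26 (1R,3E)-1-[(2R,3S)-2-[(Z)-3-(tert-butyldimethylsilyloxy)-2-iodoprop-1-enyl]-4-methylene-5-oxotetrahydrofuran-3-yl]-3-methyl-6-oxohex-3-enyl (E)-but-2-enoate
Conditions: Dess–Martin periodinane, NaHCO3, CH2Cl2, 0 °C; used at once
Reagents that add atoms: none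
Why: Buffered Dess–Martin oxidation gives the β,γ-unsaturated C3 aldehyde without conjugation.

Step 17
Reactants: 26 the iodo aldehyde
Product: 28 (6S,7S,8R,1(10)E,4Z)-8-[(E)-but-2-enoyloxy]-15-(tert-butyldimethylsilyloxy)-3-hydroxygermacra-1(10),4,11(13)-trien-12,6-olide (both C3 epimers), via alkenylchromium dichloride 27 (not isolated)
Conditions: CrCl2 (10 equiv), NiCl2 (2 mol %), DMSO, rt, slow addition to 2 mM
Reagents that add atoms: none
Why: Intramolecular Nozaki–Hiyama–Kishi reaction: zerovalent nickel inserts into the C–I bond, the alkenyl group passes to trivalent chromium with retention of the Z geometry and adds chemoselectively to the aldehyde under high dilution, closing the ten-membered ring at C3–C4; the C3 carbinol forms as an epimer mixture that is removed by oxidation in step 18.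

Step 18
Reactants: 28 the macrocyclic allylic alcohol
Product: 29 (6S,7S,8R,1(10)E,4Z)-8-[(E)-but-2-enoyloxy]-15-(tert-butyldimethylsilyloxy)-3-oxogermacra-1(10),4,11(13)-trien-12,6-olide
Conditions: Dess–Martin periodinane, NaHCO3, CH2Cl2, 0 °C
Reagents that add atoms: none
Why: Dess–Martin oxidation of the allylic alcohol gives the C3 enone and deactivates the C4=C5 alkene toward the peracid of step 19.

Step 19
Reactants: 29 the macrocyclic enone
Product: 30 (1S,6S,7S,8R,10S,4Z)-8-[(E)-but-2-enoyloxy]-15-(tert-butyldimethylsilyloxy)-1,10-epoxy-3-oxogermacra-4,11(13)-dien-12,6-olide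
Conditions: mCPBA, NaHCO3, CH2Cl2, 0 °C
Reagents that add atoms: 3-chloroperoxybenzoic acid, O=C(OO)c1cccc(Cl)c1
Why: Prilezhaev epoxidation: only the C1=C10 alkene is electron-rich, and attack on its outer face in the germacranolide conformation that holds the C14 methyl on the same side as the C7–C11 bond should give the trans (1S,10S) epoxide.

Step 20
Reactants: 30 the 3-oxo-1,10-epoxide
Product: 32 (1S,6S,7S,8R,10R,4Z)-8-[(E)-but-2-enoyloxy]-15-(tert-butyldimethylsilyloxy)-3,10-epoxy-1-hydroxygermacra-2,4,11(13)-trien-12,6-olide, via oxocarbenium ion 31 (not isolated)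
Conditions: BF3·OEt2 (0.5 equiv), CH2Cl2, −78 °C; Et3N quench
Reagents that add atoms: none
Why: BF3 binds the epoxide oxygen, the C10–O bond stretches toward the tertiary cation, and the C3 carbonyl oxygen attacks C10 from the face opposite the leaving oxygen to give oxocarbenium ion 31, which loses a C2 proton to form the C2=C3 enol ether. The closest known reaction is the acid-promoted cyclisation of β,γ-epoxy ketones to 3-hydroxy-2,3-dihydrofurans, the first stage of their conversion into furans. The oxolene ring (O, C3, C2, C1, C10) closes in the 5-endo mode at the epoxide, which is feasible because the nucleophile is an sp2 oxygen and C10 carries most of the positive charge. C10 is set by inversion of the epoxide carbon made in step 19, and C1 keeps the former epoxide oxygen with retention. The step needs attack at C10 and not C1, and it must outrun β-elimination to the 10-hydroxy-1-en-3-one, the Meinwald hydride shift and ionisation of the product's allylic hydroxyl. The tertiary C10, the fixed 1,4-relation of the carbonyl oxygen to C10, the low temperature and the early amine quench should secure this, and because C10 is quaternary the dihydrofuranol cannot aromatise.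

Step 21
Reactants: 32 the dihydrofuranol
Product: 33 (6S,7S,8R,10R,4Z)-8-[(E)-but-2-enoyloxy]-15-(tert-butyldimethylsilyloxy)-3,10-epoxy-1-oxogermacra-2,4,11(13)-trien-12,6-olide
Conditions: MnO2, CH2Cl2, rt
Reagents that add atoms: none
Why: MnO2 oxidation of the allylic C1 alcohol (activated by the enol ether) gives the 3(2H)-furanone, a vinylogous ester, while the silyl ether keeps C15 from being oxidised.

Step 22
Reactants: 33 the furanone silyl ether
Product: 34 (6S,7S,8R,10R,4Z)-8-[(E)-but-2-enoyloxy]-3,10-epoxy-15-hydroxy-1-oxogermacra-2,4,11(13)-trien-12,6-olide (CNP0225232.1)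
Conditions: HF·pyridine, pyridine/THF, 0 °C
Reagents that add atoms: none
Why: Desilylation with buffered HF·pyridine frees the C15 alcohol without conjugate addition to the α-methylene lactone or the crotonate.

**Compound list**
1 | 2-butyne-1,4-diol | OCC#CCO | starting material
2 | 4-(tert-butyldimethylsilyloxy)but-2-yn-1-ol | OCC#CCO[Si](C)(C)C(C)(C)C | intermediate
3 | cyclic sodium alkenylaluminate from 2 (Al on O and on C3, two 2-methoxyethoxy ligands) | COCCO[Al-]1(OCCOC)OCC=C1CO[Si](C)(C)C(C)(C)C.[Na+] | intermediate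
4 | (Z)-4-(tert-butyldimethylsilyloxy)-3-iodobut-2-en-1-ol | OC/C=C(\I)CO[Si](C)(C)C(C)(C)C | intermediate
5 | (Z)-4-(tert-butyldimethylsilyloxy)-3-iodobut-2-enal | O=C/C=C(\I)CO[Si](C)(C)C(C)(C)C | intermediate
6 | vinylmagnesium bromide | C=C[Mg]Br | starting material
7 | racemic (Z)-6-(tert-butyldimethylsilyloxy)-5-iodohexa-1,4-dien-3-ol | C=CC(O)/C=C(\I)CO[Si](C)(C)C(C)(C)C | intermediate
8 | (3R,4Z)-6-(tert-butyldimethylsilyloxy)-5-iodohexa-1,4-dien-3-yl acetate | C=C[C@@H](OC(C)=O)/C=C(\I)CO[Si](C)(C)C(C)(C)C | intermediate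
9 | (3R,4Z)-6-(tert-butyldimethylsilyloxy)-5-iodohexa-1,4-dien-3-ol | C=C[C@@H](O)/C=C(\I)CO[Si](C)(C)C(C)(C)C | intermediate
10 | 2-(bromomethyl)acrylic acid | C=C(CBr)C(=O)O | starting material
11 | (3R,4Z)-6-(tert-butyldimethylsilyloxy)-5-iodohexa-1,4-dien-3-yl 2-(bromomethyl)acrylate | C=C[C@@H](OC(=O)C(=C)CBr)/C=C(\I)CO[Si](C)(C)C(C)(C)C | intermediate
12 | (R)-3-(bromomethyl)-5-[(Z)-3-(tert-butyldimethylsilyloxy)-2-iodoprop-1-enyl]furan-2(5H)-one | O=C1O[C@@H](/C=C(\I)CO[Si](C)(C)C(C)(C)C)C=C1CBr | intermediate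
13 | 4-(tert-butyldimethylsilyloxy)but-1-yne | C#CCCO[Si](C)(C)C(C)(C)C | starting material
14 | ethylene oxide | C1CO1 | starting material
15 | [(E)-4-(tert-butyldimethylsilyloxy)-2-methylbut-1-enyl]dimethylaluminium | C/C(CCO[Si](C)(C)C(C)(C)C)=C\[Al](C)C | intermediate
16 | lithium butyl[(E)-4-(tert-butyldimethylsilyloxy)-2-methylbut-1-enyl]dimethylaluminate | [Li+].CCCC[Al-](C)(C)/C=C(\C)CCO[Si](C)(C)C(C)(C)C | intermediate
17 | (E)-6-(tert-butyldimethylsilyloxy)-4-methylhex-3-en-1-ol | C/C(CCO[Si](C)(C)C(C)(C)C)=C\CCO | intermediate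
18 | tert-butyl{[(E)-6-(4-methoxybenzyloxy)-3-methylhex-3-enyl]oxy}dimethylsilane | C/C(CCO[Si](C)(C)C(C)(C)C)=C\CCOCc1ccc(OC)cc1 | intermediate
19 | (E)-6-(4-methoxybenzyloxy)-3-methylhex-3-en-1-ol | C/C(CCO)=C\CCOCc1ccc(OC)cc1 | intermediate
20 | (E)-6-(4-methoxybenzyloxy)-3-methylhex-3-enal | C/C(CC=O)=C\CCOCc1ccc(OC)cc1 | intermediate
21 | allylzinc bromide from 12 (Zn on the former CH2Br carbon) | Br[Zn]CC1=C[C@H](/C=C(\I)CO[Si](C)(C)C(C)(C)C)OC1=O | intermediate
22 | Barbier alcohol: trans-lactone with C8 hydroxyl, C3 PMB ether, C4 iodide, C15 TBS ether (configured at C6, C7, C8 as in the target) | C=C1C(=O)O[C@@H](/C=C(\I)CO[Si](C)(C)C(C)(C)C)[C@@H]1[C@H](O)C/C(C)=C/CCOCc2ccc(OC)cc2 | intermediate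
23 | crotonic anhydride | C/C=C/C(=O)OC(=O)/C=C/C | starting material
24 | C8 (E)-but-2-enoate of 22 | C=C1C(=O)O[C@@H](/C=C(\I)CO[Si](C)(C)C(C)(C)C)[C@@H]1[C@H](OC(=O)/C=C/C)C/C(C)=C/CCOCc2ccc(OC)cc2 | intermediate
25 | C3 primary alcohol from 24 | C=C1C(=O)O[C@@H](/C=C(\I)CO[Si](C)(C)C(C)(C)C)[C@@H]1[C@H](OC(=O)/C=C/C)C/C(C)=C/CCO | intermediate
26 | C3 aldehyde from 25 | C=C1C(=O)O[C@@H](/C=C(\I)CO[Si](C)(C)C(C)(C)C)[C@@H]1[C@H](OC(=O)/C=C/C)C/C(C)=C/CC=O | intermediate
27 | alkenylchromium dichloride from 26 (Cr on C4) | C=C1C(=O)O[C@@H](/C=C(\[Cr](Cl)Cl)CO[Si](C)(C)C(C)(C)C)[C@@H]1[C@H](OC(=O)/C=C/C)C/C(C)=C/CC=O | intermediate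
28 | 3-hydroxygermacra-1(10)E,4Z,11(13)-trien-12,6-olide 8-crotonate, C15 TBS ether (C3 epimers) | C=C1C(=O)O[C@H]2/C=C(/CO[Si](C)(C)C(C)(C)C)C(O)C/C=C(\C)C[C@@H](OC(=O)/C=C/C)[C@H]12 | intermediate
29 | 3-oxogermacra-1(10)E,4Z,11(13)-trien-12,6-olide 8-crotonate, C15 TBS ether | C=C1C(=O)O[C@H]2/C=C(/CO[Si](C)(C)C(C)(C)C)C(=O)C/C=C(\C)C[C@@H](OC(=O)/C=C/C)[C@H]12 | intermediate
30 | (1S,10S)-1,10-epoxy-3-oxogermacra-4Z,11(13)-dien-12,6-olide 8-crotonate, C15 TBS ether | C=C1C(=O)O[C@H]2/C=C(/CO[Si](C)(C)C(C)(C)C)C(=O)C[C@@H]3O[C@@]3(C)C[C@@H](OC(=O)/C=C/C)[C@H]12 | intermediate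
31 | BF3-bound 3,10-bridged oxocarbenium ion | C=C1C(=O)O[C@H]2/C=C(/CO[Si](C)(C)C(C)(C)C)C3=[O+][C@](C)(C[C@@H](OC(=O)/C=C/C)[C@H]12)[C@@H](O[B-](F)(F)F)C3 | intermediate
32 | (1S,10R)-3,10-epoxy-1-hydroxygermacra-2,4Z,11(13)-trien-12,6-olide 8-crotonate, C15 TBS ether | C=C1C(=O)O[C@H]2/C=C(/CO[Si](C)(C)C(C)(C)C)C3=C[C@H](O)[C@@](C)(C[C@@H](OC(=O)/C=C/C)[C@H]12)O3 | intermediate
33 | (10R)-3,10-epoxy-1-oxogermacra-2,4Z,11(13)-trien-12,6-olide 8-crotonate, C15 TBS ether | C=C1C(=O)O[C@H]2/C=C(/CO[Si](C)(C)C(C)(C)C)C3=CC(=O)[C@@](C)(C[C@@H](OC(=O)/C=C/C)[C@H]12)O3 | intermediate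
34 | (6S,7S,8R,10R,4Z)-8-[(E)-but-2-enoyloxy]-3,10-epoxy-15-hydroxy-1-oxogermacra-2,4,11(13)-trien-12,6-olide | C=C1C(=O)O[C@H]2/C=C(/CO)C3=CC(=O)[C@@](C)(C[C@@H](OC(=O)/C=C/C)[C@H]12)O3 | target

**Step count and risks**

Total step count: 22. Longest linear sequence: 18 steps (steps 1–8, then 13–22); the aldehyde arm takes 4 steps (9–12).

Steps most likely to fail:

1. Step 20 (epoxy-ketone cyclisation). The activated epoxide may collapse by β-elimination toward C2, by hydride shift to a C1 ketone, or by fluoride capture, and the allylic hydroxyl of the product may ionise before the quench. Fallback, from 30 back to 33: the epoxide is opened at C10 by a C3 hydroxyl instead of the carbonyl. Luche reduction (NaBH4, CeCl3·7H2O, MeOH, −78 °C) of 30 should give the (3R)-allylic alcohol F1; its 3-epimer cannot bridge and is returned to 30 with Dess–Martin periodinane. Catalytic camphorsulfonic acid in CH2Cl2 at 0 °C should open the epoxide at the tertiary C10 with the C3 hydroxyl, again with inversion, to the 3,10-epoxy-1-ol F2 (5-endo closure of a 3,4-epoxy alcohol at a tertiary carbon). Dess–Martin oxidation gives the oxolan-3-one F3, TMSOTf/Et3N gives its silyl enol ether F4 (enolisation is possible only toward C2 because C10 is quaternary), and Saegusa–Ito oxidation with Pd(OAc)2 in MeCN introduces C2=C3 and rejoins the route at 33.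

2. Step 17 (ten-membered Nozaki–Hiyama–Kishi closure). Oligomerisation or reductive loss of iodide may outpace closure of the strained ring. Fallback, from 8 back to 28: the two carbon–carbon unions are exchanged so that the ring closes at C7–C8 by an intramolecular allylation, a known type of medium-ring closure.
   - Commercial 4-(4-methoxybenzyloxy)but-1-yne (C#CCCOCc1ccc(OC)cc1) is taken through the conditions of step 9 to (E)-6-(4-methoxybenzyloxy)-4-methylhex-3-en-1-ol F5 and oxidised with Dess–Martin periodinane to the aldehyde F6.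
   - Intermolecular CrCl2/NiCl2 coupling of F6 with acetate 8 gives the allylic alcohol F7, which is silylated (TESOTf, 2,6-lutidine) to the triethylsilyl ether F8 and deacetylated (K2CO3, MeOH) to the C6 alcohol F9.
   - Esterification with 10 as in step 7 gives the acrylate F10, and ring-closing metathesis as in step 8 gives the bromobutenolide F11.
   - DDQ frees the C8 alcohol F12, Dess–Martin oxidation gives the C8 aldehyde F13, and CrCl2 in THF at 2 mM should close the ring to the hydroxy lactone F14; its C7/C8 configuration would have to be checked against 22.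
   - Crotonylation with 23 gives the crotonate F15, and PPTS in MeOH removes the triethylsilyl group to return to 28.

3. Step 19 (epoxidation). The peracid may show poor or reversed facial selectivity on the macrocycle, and the β,γ-alkene of 29 may slip into conjugation before it is epoxidised. Fallback, from 24 back to 30: the epoxide is installed before ring closure under reagent control. Shi epoxidation of 24 with the L-fructose-derived ketone catalyst, Oxone and K2CO3 in buffered MeCN/dimethoxymethane at 0 °C should give the (1S,10S)-epoxide F16. DDQ then gives the primary alcohol F17, Dess–Martin oxidation gives the epoxy aldehyde F18, the CrCl2/NiCl2 closure of step 17 gives the macrocyclic epoxy alcohol F19, and Dess–Martin oxidation returns to 30.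

Further compounds
F1 | step 20 | (3R)-3-hydroxy analogue of 30 | C=C1C(=O)O[C@H]2/C=C(/CO[Si](C)(C)C(C)(C)C)[C@H](O)C[C@@H]3O[C@@]3(C)C[C@@H](OC(=O)/C=C/C)[C@H]12
F2 | step 20 | 3,10-epoxy-1-hydroxygermacra-4,11(13)-dienolide (oxolane; C2 saturated analogue of 32) | C=C1C(=O)O[C@H]2/C=C(/CO[Si](C)(C)C(C)(C)C)[C@H]3C[C@H](O)[C@@](C)(C[C@@H](OC(=O)/C=C/C)[C@H]12)O3
F3 | step 20 | 3,10-epoxy-1-oxo oxolanone (2,3-dihydro analogue of 33) | C=C1C(=O)O[C@H]2/C=C(/CO[Si](C)(C)C(C)(C)C)[C@H]3CC(=O)[C@@](C)(C[C@@H](OC(=O)/C=C/C)[C@H]12)O3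
F4 | step 20 | C1 trimethylsilyl enol ether of F3 | C=C1C(=O)O[C@H]2/C=C(/CO[Si](C)(C)C(C)(C)C)[C@H]3C=C(O[Si](C)(C)C)[C@@](C)(C[C@@H](OC(=O)/C=C/C)[C@H]12)O3
F5 | step 17 | (E)-6-(4-methoxybenzyloxy)-4-methylhex-3-en-1-ol | C/C(CCOCc1ccc(OC)cc1)=C\CCO
F6 | step 17 | (E)-6-(4-methoxybenzyloxy)-4-methylhex-3-enal | C/C(CCOCc1ccc(OC)cc1)=C\CC=O
F7 | step 17 | acyclic C3 allylic alcohol from 8 and F6 (C6 acetate, C8 PMB ether) | C=C[C@@H](OC(C)=O)/C=C(/CO[Si](C)(C)C(C)(C)C)C(O)C/C=C(\C)CCOCc1ccc(OC)cc1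
F8 | step 17 | C3 triethylsilyl ether of F7 | C=C[C@@H](OC(C)=O)/C=C(/CO[Si](C)(C)C(C)(C)C)C(O[Si](CC)(CC)CC)C/C=C(\C)CCOCc1ccc(OC)cc1
F9 | step 17 | C6 alcohol from F8 | C=C[C@@H](O)/C=C(/CO[Si](C)(C)C(C)(C)C)C(O[Si](CC)(CC)CC)C/C=C(\C)CCOCc1ccc(OC)cc1
F10 | step 17 | 2-(bromomethyl)acrylate of F9 | C=C[C@@H](OC(=O)C(=C)CBr)/C=C(/CO[Si](C)(C)C(C)(C)C)C(O[Si](CC)(CC)CC)C/C=C(\C)CCOCc1ccc(OC)cc1
F11 | step 17 | bromobutenolide carrying the C3–C10 chain | O=C1O[C@@H](/C=C(/CO[Si](C)(C)C(C)(C)C)C(O[Si](CC)(CC)CC)C/C=C(\C)CCOCc2ccc(OC)cc2)C=C1CBr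
F12 | step 17 | C8 primary alcohol from F11 | O=C1O[C@@H](/C=C(/CO[Si](C)(C)C(C)(C)C)C(O[Si](CC)(CC)CC)C/C=C(\C)CCO)C=C1CBr
F13 | step 17 | C8 aldehyde from F12 | O=C1O[C@@H](/C=C(/CO[Si](C)(C)C(C)(C)C)C(O[Si](CC)(CC)CC)C/C=C(\C)CC=O)C=C1CBr
F14 | step 17 | macrocyclic 8-hydroxy lactone, C3 triethylsilyl ether | C=C1C(=O)O[C@H]2/C=C(/CO[Si](C)(C)C(C)(C)C)C(O[Si](CC)(CC)CC)C/C=C(\C)C[C@@H](O)[C@H]12
F15 | step 17 | 8-crotonate of F14 | C=C1C(=O)O[C@H]2/C=C(/CO[Si](C)(C)C(C)(C)C)C(O[Si](CC)(CC)CC)C/C=C(\C)C[C@@H](OC(=O)/C=C/C)[C@H]12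
F16 | step 19 | (1S,10S)-epoxide of 24 | C=C1C(=O)O[C@@H](/C=C(\I)CO[Si](C)(C)C(C)(C)C)[C@@H]1[C@H](OC(=O)/C=C/C)C[C@]2(C)O[C@H]2CCOCc3ccc(OC)cc3
F17 | step 19 | C3 primary alcohol from F16 | C=C1C(=O)O[C@@H](/C=C(\I)CO[Si](C)(C)C(C)(C)C)[C@@H]1[C@H](OC(=O)/C=C/C)C[C@]2(C)O[C@H]2CCO
F18 | step 19 | epoxy aldehyde from F17 | C=C1C(=O)O[C@@H](/C=C(\I)CO[Si](C)(C)C(C)(C)C)[C@@H]1[C@H](OC(=O)/C=C/C)C[C@]2(C)O[C@H]2CC=O
F19 | step 19 | macrocyclic 1,10-epoxy-3-hydroxy lactone (C3 epimers) | C=C1C(=O)O[C@H]2/C=C(/CO[Si](C)(C)C(C)(C)C)C(O)C[C@@H]3O[C@@]3(C)C[C@@H](OC(=O)/C=C/C)[C@H]12
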